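**Plan**
Retrosynthesis: the C6 configuration is traced back to acid exchange at the peroxyketal; the dioxine is cut at O1–C6 and C6–OMe, then at O2–C3 (conjugate addition of a masked hydroperoxide) and at C2=C3 (Wittig). The C3–C6 ene-dicarbonyl goes back to a 2-alkylfuran, whose four ring carbons become C3–C6 of the dioxine; the chain is cut at C12′–C13′ (sorbyl coupling) and C6–C1′ (furan alkylation).
Forward: the chain is joined first (steps 1–2), the furan is opened oxidatively and homologated to the 6-oxo-2,4-dienal (steps 3–4), the peroxide is added at C3 and the aldehyde is taken to the methyl ester (steps 5–8). The 3,6-dihydro-1,2-dioxine, the only ring of the target, is closed last (step 9), and C6 is then settled (step 10).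
Enabling feature: in the 3-hydroperoxy-6-oxo-4-enoate the O–O–H on C3 and the C6 ketone sit at the two ends of C3–C4=C5–C6. Only the Z alkene lets the terminal oxygen reach C6 and close the ring O1–O2–C3–C4=C5–C6; the enone is the chromophore that lets light turn E into Z, and C6 ends as an exchangeable peroxyketal carbon.
Stereochemistry: C3 (R) comes from catalyst-controlled peroxide addition to the enal (step 6). C6 forms as both epimers in step 9 and is brought to S by acid exchange at the peroxyketal with removal of the target and recycling of the rest (step 10). The ring alkene is Z through the photochemical funnel, and the chain diene is E,E from sorbyl acetate.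

Key step: step 9

Remark: the peroxyketal carbon C6 is taken to epimerise under acid through the ring peroxycarbenium ion without loss of the C3 configuration, so its configuration is set last, under equilibrium, with chromatographic separation and recycling.

**Route**

Step 1
Reactants: 1 furan, 2 1,12-dibromododecane
Product: 4 2-(12-bromododecyl)furan, via 2-lithiofuran 3 (not isolated)
Conditions: n-BuLi, THF, 0 °C; then 2 (3 equiv), DMPU, −78 °C → rt
Reagents that add atoms: none
Why: α-Lithiation of furan followed by SN2 alkylation of the heteroaryllithium with an excess of the primary dibromide should give the monoalkylated furan (heteroarene lithiation–alkylation).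

Step 2
Reactants: 4 2-(12-bromododecyl)furan, 5 (2E,4E)-hexa-2,4-dien-1-yl acetate
Product: 7 2-[(14E,16E)-octadeca-14,16-dien-1-yl]furan, via Grignard reagent 6 (not isolated)
Conditions: Mg, THF, 40 °C; then 5, Li2CuCl4 (3 mol %), THF, −20 °C
Reagents that add atoms: none
Why: Kochi-type copper-catalysed sp3–sp3 coupling of the primary Grignard reagent at the acetate-bearing carbon of the dienyl acetate should carry the E,E geometry of sorbyl acetate unchanged into the chain.

Step 3
Reactants: 7 2-[(14E,16E)-octadeca-14,16-dien-1-yl]furan
Product: 9 (2E,18E,20E)-4-oxodocosa-2,18,20-trienal, via Z-enal 8 (not isolated)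
Conditions: NBS (1.05 equiv), NaHCO3, acetone–H2O (10:1), −20 °C; then pyridine, 0 °C → rt
Reagents that add atoms: water (O)
Why: The 2-alkylfuran is the most nucleophilic π system, so bromonium transfer and hydrolysis should open it to the cis ene-dicarbonyl (oxidative furan ring opening, a dearomatisation), and pyridine then isomerises the Z enal to the E isomer by reversible conjugate addition.

Step 4
Reactants: 9 (2E,18E,20E)-4-oxodocosa-2,18,20-trienal, 10 (triphenylphosphoranylidene)acetaldehyde
Product: 11 (2E,4E,20E,22E)-6-oxotetracosa-2,4,20,22-tetraenal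
Conditions: CH2Cl2, rt
Reagents that add atoms: none
Why: Wittig olefination with the stabilised formyl ylide should be selective for the aldehyde over the ketone and give the new C2=C3 bond as the E isomer.

Step 5
Reactants: 12 2,3-dimethylbut-2-ene
Product: 14 2-hydroperoxy-2-methoxypropane, via acetone O-oxide 13 (not isolated)
Conditions: O3, MeOH–CH2Cl2, −78 °C
Reagents that add atoms: ozone ([O-][O+]=O); methanol (CO)
Why: Criegee ozonolysis in methanol, in which the carbonyl oxide is trapped by the solvent, should give the α-methoxy hydroperoxide that serves as a masked hydrogen peroxide.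

Step 6
Reactants: 11 (2E,4E,20E,22E)-6-oxotetracosa-2,4,20,22-tetraenal, 14 2-hydroperoxy-2-methoxypropane
Product: 15 (3R,4E,20E,22E)-3-[(2-methoxypropan-2-yl)peroxy]-6-oxotetracosa-4,20,22-trienal
Conditions: (R)-2-[diphenyl(trimethylsilyloxy)methyl]pyrrolidine (10 mol %), PhCO2H (10 mol %), toluene, −20 °C
Reagents that add atoms: none
Why: Iminium-ion catalysed conjugate addition of an α-alkoxyalkyl hydroperoxide to an enal (organocatalytic asymmetric peroxidation) should form the O–C3 bond on the face left open by the diphenyl(silyloxy)methyl arm of the E,s-trans iminium ion, which on the usual shielding model gives 3R with the R catalyst, while benzoic acid protonates the enamine before it can close onto the O–O bond and addition at C3 instead of C5 leaves the C4=C5–C6=O enone intact.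

Step 7
Reactants: 15 (3R,4E,20E,22E)-3-[(2-methoxypropan-2-yl)peroxy]-6-oxotetracosa-4,20,22-trienal
Product: 16 (3R,4E,20E,22E)-3-[(2-methoxypropan-2-yl)peroxy]-6-oxotetracosa-4,20,22-trienoic acid
Conditions: NaClO2, NaH2PO4, 2-methyl-2-butene, t-BuOH–H2O, 0 °C
Reagents that add atoms: sodium chlorite ([Na+].[O-]Cl=O)
Why: Pinnick oxidation should convert the aldehyde to the acid under buffered, mildly acidic conditions and short contact at 0 °C that avoid base-induced β-elimination of the C3 peroxide, with the alkene scavenger protecting the enone and the diene from HOCl.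

Step 8
Reactants: 16 (3R,4E,20E,22E)-3-[(2-methoxypropan-2-yl)peroxy]-6-oxotetracosa-4,20,22-trienoic acid
Product: 17 methyl (3R,4E,20E,22E)-3-[(2-methoxypropan-2-yl)peroxy]-6-oxotetracosa-4,20,22-trienoate
Conditions: TMSCHN2, MeOH–toluene, 0 °C
Reagents that add atoms: (trimethylsilyl)diazomethane (C[Si](C)(C)C=[N+]=[N-])
Why: Esterification with trimethylsilyldiazomethane in methanol is fast and neutral, so neither the peroxyketal nor the β-peroxy stereocentre should be disturbed.

Step 9
Reactants: 17 methyl (3R,4E,20E,22E)-3-[(2-methoxypropan-2-yl)peroxy]-6-oxotetracosa-4,20,22-trienoate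
Product: 21 methyl 2-[(3R)-6-methoxy-6-[(14E,16E)-octadeca-14,16-dien-1-yl]-3,6-dihydro-1,2-dioxin-3-yl]acetate as the mixture of its 6S and 6R epimers, via E-hydroperoxide 18 (not isolated), via Z-hydroperoxy enone 19 (not isolated), via dioxinol 20 (not isolated)
Conditions: PPTS (10 mol %), MeOH, 0 °C, dark; then hν (350–365 nm, Pyrex), 0 °C; then TsOH·H2O (5 mol %), MeOH, 0 °C → rt
Reagents that add atoms: methanol (CO)
Why: Acid methanolysis of the 2-methoxyprop-2-yl peroxyketal frees the C3 hydroperoxide, n→π* excitation of the enone pumps the E alkene to the Z isomer, and only in that isomer can the terminal peroxide oxygen reach the C6 carbonyl, so 19 is drained thermally by 6-exo-trig hemiketalisation to dioxinol 20 while the remaining E isomer is re-excited until all material has passed through the Z form. Acid then ionises the hemiketal to the ring peroxycarbenium ion (O1=C6) and methanol adds to give the peroxyketal; the closest known reaction types are the E/Z photoisomerisation of acyclic enones, the spontaneous closure of Z-configured γ-hydroperoxy enones to 1,2-dioxin-3-ols and their acid-catalysed ketalisation with methanol. C3 is not touched and keeps the R configuration set in step 6, provided that ring closure of 19 is faster than its photoenolisation by γ-hydrogen abstraction, which the acid catalyst and a low light flux are meant to secure. The new stereocentre C6 forms through the planar peroxycarbenium ion with no strong bias from the remote C3 substituent, so 21 is expected as both C6 epimers in comparable amounts, and its configuration is settled in step 10. The remote E,E-diene does not absorb above 300 nm and the short-lived triplet of the acyclic enone should not sensitise it.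

Step 10
Reactants: 21 methyl 2-[(3R)-6-methoxy-6-[(14E,16E)-octadeca-14,16-dien-1-yl]-3,6-dihydro-1,2-dioxin-3-yl]acetate (mixture of the 6S and 6R epimers)
Product: 22 xestin B (methyl 2-[(3R,6S)-6-methoxy-6-[(14E,16E)-octadeca-14,16-dien-1-yl]-3,6-dihydro-1,2-dioxin-3-yl]acetate)
Conditions: SiO2 chromatography (22 collected); 6R-enriched remainder: TsOH·H2O (5 mol %), MeOH, rt, to constant epimer ratio; SiO2 again; cycle repeated
Reagents that add atoms: methanol (CO)
Why: Acid ionises the peroxyketal to the ring peroxycarbenium ion (O1=C6) and methanol re-adds from either face (ketal exchange, epimerisation at an anomeric-type centre), which leaves C3 untouched, so each pass should turn part of the 6R component into the 6S epimer, and removal of 22 with resubmission of the remainder funnels the material into 22; both epimers can place OMe pseudoaxial and the chain pseudoequatorial and differ only in the pseudoaxial or pseudoequatorial position of the C3 side chain, so comparable amounts are expected at equilibrium.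

**Compound list**
1 | furan | c1ccoc1 | starting material
2 | 1,12-dibromododecane | BrCCCCCCCCCCCCBr | starting material
3 | 2-lithiofuran | [Li]c1ccco1 | intermediate
4 | 2-(12-bromododecyl)furan | BrCCCCCCCCCCCCc1ccco1 | intermediate
5 | (2E,4E)-hexa-2,4-dien-1-yl acetate (sorbyl acetate) | C/C=C/C=C/COC(C)=O | starting material
6 | [12-(furan-2-yl)dodecyl]magnesium bromide | Br[Mg]CCCCCCCCCCCCc1ccco1 | intermediate
7 | 2-[(14E,16E)-octadeca-14,16-dien-1-yl]furan | C/C=C/C=C/CCCCCCCCCCCCCc1ccco1 | intermediate
8 | (2Z,18E,20E)-4-oxodocosa-2,18,20-trienal | C/C=C/C=C/CCCCCCCCCCCCCC(=O)/C=C\C=O | intermediate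
9 | (2E,18E,20E)-4-oxodocosa-2,18,20-trienal | C/C=C/C=C/CCCCCCCCCCCCCC(=O)/C=C/C=O | intermediate
10 | (triphenylphosphoranylidene)acetaldehyde | O=CC=P(c1ccccc1)(c1ccccc1)c1ccccc1 | starting material
11 | (2E,4E,20E,22E)-6-oxotetracosa-2,4,20,22-tetraenal | C/C=C/C=C/CCCCCCCCCCCCCC(=O)/C=C/C=C/C=O | intermediate
12 | 2,3-dimethylbut-2-ene | CC(C)=C(C)C | starting material
13 | acetone O-oxide | CC(C)=[O+][O-] | intermediate
14 | 2-hydroperoxy-2-methoxypropane (2-methoxyprop-2-yl hydroperoxide) | COC(C)(C)OO | intermediate
15 | (3R,4E,20E,22E)-3-[(2-methoxypropan-2-yl)peroxy]-6-oxotetracosa-4,20,22-trienal | C/C=C/C=C/CCCCCCCCCCCCCC(=O)/C=C/[C@@H](CC=O)OOC(C)(C)OC | intermediate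
16 | (3R,4E,20E,22E)-3-[(2-methoxypropan-2-yl)peroxy]-6-oxotetracosa-4,20,22-trienoic acid | C/C=C/C=C/CCCCCCCCCCCCCC(=O)/C=C/[C@@H](CC(=O)O)OOC(C)(C)OC | intermediate
17 | methyl (3R,4E,20E,22E)-3-[(2-methoxypropan-2-yl)peroxy]-6-oxotetracosa-4,20,22-trienoate | C/C=C/C=C/CCCCCCCCCCCCCC(=O)/C=C/[C@@H](CC(=O)OC)OOC(C)(C)OC | intermediate
18 | methyl (3R,4E,20E,22E)-3-hydroperoxy-6-oxotetracosa-4,20,22-trienoate | C/C=C/C=C/CCCCCCCCCCCCCC(=O)/C=C/[C@@H](CC(=O)OC)OO | intermediate
19 | methyl (3R,4Z,20E,22E)-3-hydroperoxy-6-oxotetracosa-4,20,22-trienoate | C/C=C/C=C/CCCCCCCCCCCCCC(=O)/C=C\[C@@H](CC(=O)OC)OO | intermediate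
20 | methyl 2-[(3R)-6-hydroxy-6-[(14E,16E)-octadeca-14,16-dien-1-yl]-3,6-dihydro-1,2-dioxin-3-yl]acetate (both C6 epimers) | C/C=C/C=C/CCCCCCCCCCCCCC1(O)C=C[C@@H](CC(=O)OC)OO1 | intermediate
21 | methyl 2-[(3R)-6-methoxy-6-[(14E,16E)-octadeca-14,16-dien-1-yl]-3,6-dihydro-1,2-dioxin-3-yl]acetate (mixture of the 6S and 6R epimers) | C/C=C/C=C/CCCCCCCCCCCCCC1(OC)C=C[C@@H](CC(=O)OC)OO1 | intermediate
22 | xestin B, methyl 2-[(3R,6S)-6-methoxy-6-[(14E,16E)-octadeca-14,16-dien-1-yl]-3,6-dihydro-1,2-dioxin-3-yl]acetate | C/C=C/C=C/CCCCCCCCCCCCC[C@@]1(OC)C=C[C@@H](CC(=O)OC)OO1 | target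

**Count**
Total steps: 10. Longest linear sequence: 9 steps (1–4 and 6–10); step 5 prepares reagent 14.

**Steps most likely to fail**

Step 6. The enamine formed after peroxide addition may close onto the O–O bond (epoxide formation at C2–C3), addition may occur at C5, or reversible addition may erode the facial selectivity. The fallback uses no iminium catalysis and closes the ring by a base-mediated peroxy-Michael addition; it sets out from 8, which is taken from step 3 before pyridine is added. Wittig reaction of 8 with methyl (triphenylphosphoranylidene)acetate (CH2Cl2, 0 °C) should give methyl (2E,4Z,20E,22E)-6-oxotetracosa-2,4,20,22-tetraenoate F1, which keeps the Z alkene inherited from the furan. Urea–H2O2 with Sc(OTf)3 (catalytic) in MeOH should convert the ketone into racemic methyl (2E,4Z,20E,22E)-6-hydroperoxy-6-methoxytetracosa-2,4,20,22-tetraenoate F2. Et2NH in CF3CH2OH should then close the ring by 6-exo-trig addition of the hydroperoxide to C3 of the enoate. This gives all four stereoisomers: 22, its C6 epimer methyl 2-[(3R,6R)-6-methoxy-6-[(14E,16E)-octadeca-14,16-dien-1-yl]-3,6-dihydro-1,2-dioxin-3-yl]acetate F3, and their enantiomers methyl 2-[(3S,6R)-6-methoxy-6-[(14E,16E)-octadeca-14,16-dien-1-yl]-3,6-dihydro-1,2-dioxin-3-yl]acetate F4 and methyl 2-[(3S,6S)-6-methoxy-6-[(14E,16E)-octadeca-14,16-dien-1-yl]-3,6-dihydro-1,2-dioxin-3-yl]acetate F5. The two diastereomeric pairs are separated on silica and 22 is separated from its enantiomer F4 by preparative HPLC on a chiral stationary phase; the fallback comes back to the route at 22.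

Step 9. When acid, methanol and light act together on the free hydroperoxide, Hock-type cleavage, conjugate addition of methanol to the enone, or photoenolisation of the transient Z enone (γ-hydrogen abstraction at C3, which would erode the C3 configuration) may outrun ring closure. The fallback uncouples the three events and makes the C6 methoxy group by O-alkylation instead of ketal exchange; it sets out from 17. Methanolysis in the dark (PPTS, MeOH, 0 °C) gives 18, which is isolated. Irradiation of 18 alone in CH2Cl2 at −40 °C without acid lets 19 close spontaneously to 20, which is isolated. The hemiketal hydroxyl of 20 is then methylated with MeOTf and 2,6-di-tert-butyl-4-methylpyridine (CH2Cl2, −40 °C); this forms the O–CH3 bond without ionising C6 and gives both C6 epimers. The fallback comes back at 21 and makes no compound outside the list.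

Step 3. Bromonium transfer to the chain diene (bromohydrin formation) or over-oxidation may compete with opening of the furan. The fallback oxidises the furan before the diene is present and carries it as a masked ene-dicarbonyl; it sets out from 4. Methoxylation of the furan (Br2, Na2CO3, MeOH, −40 °C) should give 2-(12-bromododecyl)-2,5-dimethoxy-2,5-dihydrofuran F6. Mg in THF gives [12-(2,5-dimethoxy-2,5-dihydrofuran-2-yl)dodecyl]magnesium bromide F7, which is coupled with 5 (Li2CuCl4 catalytic, THF, −20 °C) to 2,5-dimethoxy-2-[(14E,16E)-octadeca-14,16-dien-1-yl]-2,5-dihydrofuran F8. Hydrolysis (dilute aqueous H2SO4, acetone, 0 °C) releases 8 and pyridine isomerises it; the fallback comes back at 9.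

Further compounds
F1 | step 6 | methyl (2E,4Z,20E,22E)-6-oxotetracosa-2,4,20,22-tetraenoate | C/C=C/C=C/CCCCCCCCCCCCCC(=O)/C=C\C=C\C(=O)OC
F2 | step 6 | methyl (2E,4Z,20E,22E)-6-hydroperoxy-6-methoxytetracosa-2,4,20,22-tetraenoate (racemic) | C/C=C/C=C/CCCCCCCCCCCCCC(OC)(OO)/C=C\C=C\C(=O)OC
F3 | step 6 | methyl 2-[(3R,6R)-6-methoxy-6-[(14E,16E)-octadeca-14,16-dien-1-yl]-3,6-dihydro-1,2-dioxin-3-yl]acetate | C/C=C/C=C/CCCCCCCCCCCCC[C@]1(OC)C=C[C@@H](CC(=O)OC)OO1
F4 | step 6 | methyl 2-[(3S,6R)-6-methoxy-6-[(14E,16E)-octadeca-14,16-dien-1-yl]-3,6-dihydro-1,2-dioxin-3-yl]acetate | C/C=C/C=C/CCCCCCCCCCCCC[C@]1(OC)C=C[C@H](CC(=O)OC)OO1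
F5 | step 6 | methyl 2-[(3S,6S)-6-methoxy-6-[(14E,16E)-octadeca-14,16-dien-1-yl]-3,6-dihydro-1,2-dioxin-3-yl]acetate | C/C=C/C=C/CCCCCCCCCCCCC[C@@]1(OC)C=C[C@H](CC(=O)OC)OO1
F0 | step 9 | none | none
F6 | step 3 | 2-(12-bromododecyl)-2,5-dimethoxy-2,5-dihydrofuran | COC1C=CC(CCCCCCCCCCCCBr)(OC)O1
F7 | step 3 | [12-(2,5-dimethoxy-2,5-dihydrofuran-2-yl)dodecyl]magnesium bromide | COC1C=CC(CCCCCCCCCCCC[Mg]Br)(OC)O1
F8 | step 3 | 2,5-dimethoxy-2-[(14E,16E)-octadeca-14,16-dien-1-yl]-2,5-dihydrofuran | COC1C=CC(CCCCCCCCCCCCC/C=C/C=C/C)(OC)O1
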